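**Retrosynthetic overview**

1. Target ⇒ a bicyclic 5‑hydroxy‑chromene‑4,7‑dione lacking the side chain, plus 3‑phenylpropynal. The C6–CH(Ph) bond and the benzylic centre come from a carbene‑catalysed Coates–Claisen annulation, followed by opening of the enol lactone.
2. Chromenedione ⇒ a 5‑acetyl‑2,3‑dihydro‑4H‑pyran‑4‑one carrying C(prenyl)(lavandulyl)CO2Me on C6, by Dieckmann‑type closure of the C6–C7 bond (ring A). The enabling feature is that ring A is a cyclic β‑triketone: C7(=O) lies between the fully substituted, non‑enolisable C8 and C6, which is the α‑carbon of the C5 carbonyl, and both arms sit cis on the C4a=C8a double bond shared with ring B.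
3. Acetylpyranone ⇒ C5–H pyranone (bromination, Stille acetylation) ⇒ δ‑silyloxy β‑diketone (cyclodehydration gives ring B) ⇒ quaternary methyl ketone + (2R,3R)‑3‑silyloxy‑2‑methylbutanoyl chloride (crossed Claisen).
4. Quaternary ketone ⇒ methyl acetoacetate + (S)‑lavandulyl iodide (Evans alkylation), then valine‑enamine‑directed prenylation (C8). Acid fragment ⇒ methyl (R)‑3‑hydroxybutanoate by Fráter–Seebach methylation (C2, C3).
5. Ring order: ring B (dihydropyranone) first, ring A (carbocycle) second.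

Key step: step 15

Remark: the direction of asymmetric induction in steps 7 and 16 is assigned by analogy with the parent reactions; the opposite face is reached by running step 7 in THF instead of toluene/HMPA and step 16 with the mirror‑image triazolium salt, so either outcome of a model study can be accommodated.

**Route**

Step 1
Reactants: 1 (4S)-4-benzyl-1,3-oxazolidin-2-one; 2 3-methylbut-2-enoyl chloride
Product: 3 (4S)-4-benzyl-3-(3-methylbut-2-enoyl)-1,3-oxazolidin-2-one
Conditions: n-BuLi, THF, −78 °C; then 2, −78 → 0 °C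
Reagents that add atoms: none
Why: N‑acylation of the lithiated oxazolidinone by the acid chloride (standard loading of the chiral auxiliary); no stereocentre is formed.

Step 2
Reactants: 3 (4S)-4-benzyl-3-(3-methylbut-2-enoyl)-1,3-oxazolidin-2-one; 4 1-bromo-3-methylbut-2-ene (prenyl bromide)
Product: 5 (4S)-4-benzyl-3-[(2S)-5-methyl-2-(prop-1-en-2-yl)hex-4-enoyl]-1,3-oxazolidin-2-one
Conditions: NaN(SiMe3)2, THF, −78 °C; then 4, −78 → −40 °C
Reagents that add atoms: none
Why: Evans asymmetric alkylation: γ‑deprotonation gives the chelated (Z)‑dienolate, which should be alkylated at the α‑carbon on the face opposite the benzyl group, setting the (S) centre and leaving the double bond in the isopropenyl position.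

Step 3
Reactants: 5 (4S)-4-benzyl-3-[(2S)-5-methyl-2-(prop-1-en-2-yl)hex-4-enoyl]-1,3-oxazolidin-2-one
Product: 6 (2S)-5-methyl-2-(prop-1-en-2-yl)hex-4-en-1-ol ((S)-lavandulol)
Conditions: LiBH4, H2O (1 equiv), Et2O, 0 °C
Reagents that add atoms: none
Why: Reductive cleavage of the imide by hydride gives the primary alcohol and returns the auxiliary; the non‑conjugated α‑centre should not epimerise under these non‑basic conditions.

Step 4
Reactants: 6 (2S)-5-methyl-2-(prop-1-en-2-yl)hex-4-en-1-ol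
Product: 7 (2S)-1-iodo-5-methyl-2-(prop-1-en-2-yl)hex-4-ene ((S)-lavandulyl iodide)
Conditions: I2, PPh3, imidazole, CH2Cl2, 0 °C → rt
Reagents that add atoms: iodine, II
Why: Appel‑type iodination of a primary alcohol; substitution occurs at CH2, so the stereocentre is untouched.

Step 5
Reactants: 8 methyl 3-oxobutanoate (methyl acetoacetate); 7 (2S)-1-iodo-5-methyl-2-(prop-1-en-2-yl)hex-4-ene
Product: 9 methyl (4R)-2-acetyl-7-methyl-4-(prop-1-en-2-yl)oct-6-enoate (both C2 epimers)
Conditions: NaH, THF/DMF, 0 °C; then 7, 60 °C (8 in excess)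
Reagents that add atoms: none
Why: Acetoacetic ester alkylation (SN2 of the sodium enolate at the primary iodide); the new C2 centre forms unselectively, which is immaterial because C2 becomes planar in step 6.

Step 6
Reactants: 9 methyl (4R)-2-acetyl-7-methyl-4-(prop-1-en-2-yl)oct-6-enoate; 10 tert-butyl D-valinate
Product: 11 methyl (2Z)-3-{[(2R)-1-tert-butoxy-3-methyl-1-oxobutan-2-yl]amino}-2-[(2R)-5-methyl-2-(prop-1-en-2-yl)hex-4-en-1-yl]but-2-enoate
Conditions: BF3·OEt2 (cat.), benzene, reflux, Dean–Stark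
Reagents that add atoms: none
Why: Condensation of the ketone with the primary amine gives the hydrogen‑bonded (Z)‑β‑enamino ester, which installs the valine‑derived chiral controller.

Step 7
Reactants: 11 methyl (2Z)-3-{[(2R)-1-tert-butoxy-3-methyl-1-oxobutan-2-yl]amino}-2-[(2R)-5-methyl-2-(prop-1-en-2-yl)hex-4-en-1-yl]but-2-enoate; 4 1-bromo-3-methylbut-2-ene
Product: 13 methyl (2S,4R)-2-acetyl-7-methyl-2-(3-methylbut-2-en-1-yl)-4-(prop-1-en-2-yl)oct-6-enoate, via ketimine 12 (not isolated)
Conditions: LiN(iPr)2, toluene, HMPA (1 equiv), −78 °C; 4, −78 → −55 °C; then 1 M HCl, Et2O, 0 °C → rt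
Reagents that add atoms: water, O
Why: N‑lithiation gives a chelated aza‑enolate (Li bound to N and the tert‑butyl ester carbonyl) in which the D‑valine unit differentiates the two faces; in toluene/HMPA prenyl bromide should attack C2 from the Re face and set the quaternary centre (asymmetric alkylation of chiral enamines of α‑alkyl β‑keto esters); mild acid hydrolysis of the ketimine then releases the ketone and the auxiliary.

Step 8
Reactants: 14 methyl (3R)-3-hydroxybutanoate
Product: 15 methyl (2R,3R)-3-hydroxy-2-methylbutanoate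
Conditions: LiN(iPr)2 (2.1 equiv), THF, −50 → −20 °C; MeI, DMPU, −78 → 0 °C
Reagents that add atoms: iodomethane, CI
Why: Fráter–Seebach alkylation: the chelated alkoxide–enolate dianion should be methylated on the face anti to the C3 methyl group, giving the anti (2R,3R) product.

Step 9
Reactants: 15 methyl (2R,3R)-3-hydroxy-2-methylbutanoate
Product: 16 methyl (2R,3R)-3-[(tert-butyldimethylsilyl)oxy]-2-methylbutanoate
Conditions: TBSCl, imidazole, DMF, rt
Reagents that add atoms: tert-butyldimethylsilyl chloride, CC(C)(C)[Si](C)(C)Cl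
Why: Silylation of the secondary alcohol protects it through the acylation in step 11; no stereocentre is affected.

Step 10
Reactants: 16 methyl (2R,3R)-3-[(tert-butyldimethylsilyl)oxy]-2-methylbutanoate
Product: 17 (2R,3R)-3-[(tert-butyldimethylsilyl)oxy]-2-methylbutanoic acid
Conditions: LiOH, THF/MeOH/H2O, rt; then 1 M HCl to pH 3, 0 °C
Reagents that add atoms: lithium hydroxide, [Li+].[OH-]
Why: Saponification of the methyl ester; the secondary silyl ether should survive and the α‑centre is not enolised under these conditions.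

Step 11
Reactants: 17 (2R,3R)-3-[(tert-butyldimethylsilyl)oxy]-2-methylbutanoic acid; 13 methyl (2S,4R)-2-acetyl-7-methyl-2-(3-methylbut-2-en-1-yl)-4-(prop-1-en-2-yl)oct-6-enoate
Product: 19 methyl (2S,4R)-2-{(4R,5R)-5-[(tert-butyldimethylsilyl)oxy]-4-methyl-3-oxohexanoyl}-7-methyl-2-(3-methylbut-2-en-1-yl)-4-(prop-1-en-2-yl)oct-6-enoate, via acid chloride 18 (not isolated)
Conditions: 17, 1-chloro-N,N,2-trimethylprop-1-en-1-amine, CH2Cl2, 0 °C → rt; then 13, MgBr2·OEt2, iPr2NEt, CH2Cl2, rt
Reagents that add atoms: none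
Why: Neutral conversion of the acid into its chloride, then crossed Claisen condensation by soft enolisation: the MgBr2‑bound methyl ketone (its only enolisable position) is deprotonated by the amine and C‑acylated to the β‑diketone; any epimerisation α to the new ketone is tolerable because that centre can be equilibrated to the more stable trans arrangement once ring B exists.

Step 12
Reactants: 19 methyl (2S,4R)-2-{(4R,5R)-5-[(tert-butyldimethylsilyl)oxy]-4-methyl-3-oxohexanoyl}-7-methyl-2-(3-methylbut-2-en-1-yl)-4-(prop-1-en-2-yl)oct-6-enoate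
Product: 21 methyl (2S,4R)-2-[(2R,3R)-2,3-dimethyl-4-oxo-3,4-dihydro-2H-pyran-6-yl]-7-methyl-2-(3-methylbut-2-en-1-yl)-4-(prop-1-en-2-yl)oct-6-enoate, via hydroxy diketone 20 (not isolated)
Conditions: HF·pyridine, THF, 0 °C → rt; then TsOH·H2O (cat.), CH2Cl2, 4 Å MS, rt
Reagents that add atoms: none
Why: Desilylation followed by acid‑catalysed hemiketalisation and dehydration (cyclodehydration of a δ‑hydroxy β‑diketone, six‑membered) gives the 2,3‑dihydro‑4H‑pyran‑4‑one; the hydroxyl can only reach the carbonyl next to the quaternary carbon, which fixes the ring oxygen on C6, and the (2R,3R)‑trans dimethyl pattern is carried in unchanged.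

Step 13
Reactants: 21 methyl (2S,4R)-2-[(2R,3R)-2,3-dimethyl-4-oxo-3,4-dihydro-2H-pyran-6-yl]-7-methyl-2-(3-methylbut-2-en-1-yl)-4-(prop-1-en-2-yl)oct-6-enoate
Product: 22 methyl (2S,4R)-2-[(2R,3R)-5-bromo-2,3-dimethyl-4-oxo-3,4-dihydro-2H-pyran-6-yl]-7-methyl-2-(3-methylbut-2-en-1-yl)-4-(prop-1-en-2-yl)oct-6-enoate
Conditions: NBS (1.0 equiv), NaHCO3, CH2Cl2, 0 °C, dark
Reagents that add atoms: N-bromosuccinimide, O=C1CCC(=O)N1Br
Why: Electrophilic substitution of the vinylogous ester at its nucleophilic α‑carbon (pyranone C5, the only enol‑ether‑type position), with loss of the C5 proton; the isolated alkenes should react more slowly in the absence of a nucleophile or radical initiator.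

Step 14
Reactants: 22 methyl (2S,4R)-2-[(2R,3R)-5-bromo-2,3-dimethyl-4-oxo-3,4-dihydro-2H-pyran-6-yl]-7-methyl-2-(3-methylbut-2-en-1-yl)-4-(prop-1-en-2-yl)oct-6-enoate; 23 tributyl(1-ethoxyethenyl)stannane
Product: 25 methyl (2S,4R)-2-[(2R,3R)-5-acetyl-2,3-dimethyl-4-oxo-3,4-dihydro-2H-pyran-6-yl]-7-methyl-2-(3-methylbut-2-en-1-yl)-4-(prop-1-en-2-yl)oct-6-enoate, via enol ether 24 (not isolated)
Conditions: PdCl2(PPh3)2 (5 mol%), toluene, 95 °C; then 1 M HCl, THF, rt
Reagents that add atoms: water, O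
Why: Stille coupling of the α‑bromo enone with the acetyl‑anion equivalent, then hydrolysis of the enol ether to the methyl ketone; no stereocentre is involved.

Step 15
Reactants: 25 methyl (2S,4R)-2-[(2R,3R)-5-acetyl-2,3-dimethyl-4-oxo-3,4-dihydro-2H-pyran-6-yl]-7-methyl-2-(3-methylbut-2-en-1-yl)-4-(prop-1-en-2-yl)oct-6-enoate
Product: 26 (2R,3R,8S)-5-hydroxy-2,3-dimethyl-8-(3-methylbut-2-en-1-yl)-8-[(2R)-5-methyl-2-(prop-1-en-2-yl)hex-4-en-1-yl]-2,3-dihydro-4H-chromene-4,7(8H)-dione
Conditions: LiN(SiMe3)2 (2.5 equiv), THF, −78 → 0 °C; then 1 M HCl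
Reagents that add atoms: none
Why: The amide base removes a proton from the acetyl methyl group on pyranone C5 (lithium held between the acetyl and C4 carbonyl oxygens), and the enolate carbon attacks the methyl ester on the quaternary carbon attached to the neighbouring C6; collapse of the tetrahedral intermediate with loss of methoxide gives the cyclic β‑triketone, which is deprotonated at once to its delocalised enolate, the sink that makes the Claisen step irreversible. The closest known reaction type is the Dieckmann‑type (intramolecular Claisen) cyclisation of δ‑keto esters with an α‑quaternary ester carbon to 4,4‑disubstituted cyclohexane‑1,3‑diones and dearomatised acylphloroglucinols. Ring A closes in the 6‑(enolexo)‑exo‑trig mode. No stereocentre is formed: C8 is already quaternary and cannot epimerise, and C2/C3 of ring B are spectators (C3, if it enolises, should return to the more stable trans arrangement). The selectivity needed is enolisation at the acetyl CH3 rather than at C3–H, whose enolate could expel the ring oxygen; it is secured by kinetic deprotonation of the unhindered methyl group at −78 °C, by the fact that only this enolate has an electrophile within reach (attack from C3 would give a bridgehead alkene), and by the rigid cis placement of nucleophile and electrophile on the ring B double bond. The step turns the monocyclic pyranone into the complete bicyclic core and makes C6 the carbon of a stable enol, which is the nucleophile the next, stereodefining C–C bond formation needs.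

Step 16
Reactants: 26 (2R,3R,8S)-5-hydroxy-2,3-dimethyl-8-(3-methylbut-2-en-1-yl)-8-[(2R)-5-methyl-2-(prop-1-en-2-yl)hex-4-en-1-yl]-2,3-dihydro-4H-chromene-4,7(8H)-dione; 27 3-phenylprop-2-ynal
Product: 30 (3S)-3-{(2R,3R,8S)-5-hydroxy-2,3-dimethyl-8-(3-methylbut-2-en-1-yl)-8-[(2R)-5-methyl-2-(prop-1-en-2-yl)hex-4-en-1-yl]-4,7-dioxo-3,4,7,8-tetrahydro-2H-chromen-6-yl}-3-phenylpropanoic acid (CNP0150579.1), via O7 enol lactone 28 (not isolated), via O5 enol lactone 29 (not isolated)
Conditions: (5aS,10bR)-2-mesityl-5a,10b-dihydro-4H,6H-indeno[2,1-b][1,2,4]triazolo[4,3-d][1,4]oxazin-2-ium chloride (10 mol%), toluene, 40 °C; then LiOH, THF/H2O, 0 °C; 1 M HCl to pH 3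
Reagents that add atoms: water (delivered as aqueous LiOH), O
Why: The triazolium‑derived carbene converts the ynal into an α,β‑unsaturated acyl azolium, to which the stable enol of 26 adds through its only free carbon, C6 (1,2‑addition then [3,3] shift, Coates–Claisen annulation), the aminoindanol backbone deciding the face of the cinnamoyl unit and hence the benzylic centre under catalyst control; lactonisation by either enol oxygen (O7 gives 28, O5 gives 29) releases the catalyst, and LiOH should open both enol lactones to the same acid.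

**Compound list**

1 | (4S)-4-benzyl-1,3-oxazolidin-2-one | O=C1N[C@@H](Cc2ccccc2)CO1 | starting material
2 | 3-methylbut-2-enoyl chloride | CC(C)=CC(=O)Cl | starting material
3 | (4S)-4-benzyl-3-(3-methylbut-2-enoyl)-1,3-oxazolidin-2-one | CC(C)=CC(=O)N1[C@@H](Cc2ccccc2)COC1=O | intermediate
4 | 1-bromo-3-methylbut-2-ene (prenyl bromide) | CC(C)=CCBr | starting material
5 | (4S)-4-benzyl-3-[(2S)-5-methyl-2-(prop-1-en-2-yl)hex-4-enoyl]-1,3-oxazolidin-2-one | C=C(C)[C@H](CC=C(C)C)C(=O)N1[C@@H](Cc2ccccc2)COC1=O | intermediate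
6 | (2S)-5-methyl-2-(prop-1-en-2-yl)hex-4-en-1-ol ((S)-lavandulol) | C=C(C)[C@H](CC=C(C)C)CO | intermediate
7 | (2S)-1-iodo-5-methyl-2-(prop-1-en-2-yl)hex-4-ene ((S)-lavandulyl iodide) | C=C(C)[C@H](CC=C(C)C)CI | intermediate
8 | methyl 3-oxobutanoate (methyl acetoacetate) | COC(=O)CC(C)=O | starting material
9 | methyl (4R)-2-acetyl-7-methyl-4-(prop-1-en-2-yl)oct-6-enoate (both C2 epimers) | C=C(C)[C@H](CC=C(C)C)CC(C(C)=O)C(=O)OC | intermediate
10 | tert-butyl D-valinate | CC(C)[C@@H](N)C(=O)OC(C)(C)C | starting material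
11 | methyl (2Z)-3-{[(2R)-1-tert-butoxy-3-methyl-1-oxobutan-2-yl]amino}-2-[(2R)-5-methyl-2-(prop-1-en-2-yl)hex-4-en-1-yl]but-2-enoate | C=C(C)[C@H](CC=C(C)C)C/C(C(=O)OC)=C(\C)N[C@H](C(C)C)C(=O)OC(C)(C)C | intermediate
12 | methyl (2S,4R)-2-{N-[(2R)-1-tert-butoxy-3-methyl-1-oxobutan-2-yl]ethanimidoyl}-7-methyl-2-(3-methylbut-2-en-1-yl)-4-(prop-1-en-2-yl)oct-6-enoate (ketimine) | C=C(C)[C@H](CC=C(C)C)C[C@](CC=C(C)C)(C(=O)OC)C(C)=N[C@H](C(C)C)C(=O)OC(C)(C)C | intermediate
13 | methyl (2S,4R)-2-acetyl-7-methyl-2-(3-methylbut-2-en-1-yl)-4-(prop-1-en-2-yl)oct-6-enoate | C=C(C)[C@H](CC=C(C)C)C[C@](CC=C(C)C)(C(=O)OC)C(C)=O | intermediate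
14 | methyl (3R)-3-hydroxybutanoate | C[C@@H](O)CC(=O)OC | starting material
15 | methyl (2R,3R)-3-hydroxy-2-methylbutanoate | COC(=O)[C@H](C)[C@@H](C)O | intermediate
16 | methyl (2R,3R)-3-[(tert-butyldimethylsilyl)oxy]-2-methylbutanoate | COC(=O)[C@H](C)[C@@H](C)O[Si](C)(C)C(C)(C)C | intermediate
17 | (2R,3R)-3-[(tert-butyldimethylsilyl)oxy]-2-methylbutanoic acid | OC(=O)[C@H](C)[C@@H](C)O[Si](C)(C)C(C)(C)C | intermediate
18 | (2R,3R)-3-[(tert-butyldimethylsilyl)oxy]-2-methylbutanoyl chloride | ClC(=O)[C@H](C)[C@@H](C)O[Si](C)(C)C(C)(C)C | intermediate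
19 | methyl (2S,4R)-2-{(4R,5R)-5-[(tert-butyldimethylsilyl)oxy]-4-methyl-3-oxohexanoyl}-7-methyl-2-(3-methylbut-2-en-1-yl)-4-(prop-1-en-2-yl)oct-6-enoate | C=C(C)[C@H](CC=C(C)C)C[C@](CC=C(C)C)(C(=O)OC)C(=O)CC(=O)[C@H](C)[C@@H](C)O[Si](C)(C)C(C)(C)C | intermediate
20 | methyl (2S,4R)-2-[(4R,5R)-5-hydroxy-4-methyl-3-oxohexanoyl]-7-methyl-2-(3-methylbut-2-en-1-yl)-4-(prop-1-en-2-yl)oct-6-enoate | C=C(C)[C@H](CC=C(C)C)C[C@](CC=C(C)C)(C(=O)OC)C(=O)CC(=O)[C@H](C)[C@@H](C)O | intermediate
21 | methyl (2S,4R)-2-[(2R,3R)-2,3-dimethyl-4-oxo-3,4-dihydro-2H-pyran-6-yl]-7-methyl-2-(3-methylbut-2-en-1-yl)-4-(prop-1-en-2-yl)oct-6-enoate | C=C(C)[C@H](CC=C(C)C)C[C@](CC=C(C)C)(C(=O)OC)C1=CC(=O)[C@H](C)[C@@H](C)O1 | intermediate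
22 | methyl (2S,4R)-2-[(2R,3R)-5-bromo-2,3-dimethyl-4-oxo-3,4-dihydro-2H-pyran-6-yl]-7-methyl-2-(3-methylbut-2-en-1-yl)-4-(prop-1-en-2-yl)oct-6-enoate | C=C(C)[C@H](CC=C(C)C)C[C@](CC=C(C)C)(C(=O)OC)C1=C(Br)C(=O)[C@H](C)[C@@H](C)O1 | intermediate
23 | tributyl(1-ethoxyethenyl)stannane | CCCC[Sn](CCCC)(CCCC)C(=C)OCC | starting material
24 | methyl (2S,4R)-2-[(2R,3R)-5-(1-ethoxyethenyl)-2,3-dimethyl-4-oxo-3,4-dihydro-2H-pyran-6-yl]-7-methyl-2-(3-methylbut-2-en-1-yl)-4-(prop-1-en-2-yl)oct-6-enoate | C=C(C)[C@H](CC=C(C)C)C[C@](CC=C(C)C)(C(=O)OC)C1=C(C(=C)OCC)C(=O)[C@H](C)[C@@H](C)O1 | intermediate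
25 | methyl (2S,4R)-2-[(2R,3R)-5-acetyl-2,3-dimethyl-4-oxo-3,4-dihydro-2H-pyran-6-yl]-7-methyl-2-(3-methylbut-2-en-1-yl)-4-(prop-1-en-2-yl)oct-6-enoate | C=C(C)[C@H](CC=C(C)C)C[C@](CC=C(C)C)(C(=O)OC)C1=C(C(C)=O)C(=O)[C@H](C)[C@@H](C)O1 | intermediate
26 | (2R,3R,8S)-5-hydroxy-2,3-dimethyl-8-(3-methylbut-2-en-1-yl)-8-[(2R)-5-methyl-2-(prop-1-en-2-yl)hex-4-en-1-yl]-2,3-dihydro-4H-chromene-4,7(8H)-dione | C=C(C)[C@H](CC=C(C)C)C[C@]1(CC=C(C)C)C(=O)C=C(O)C2=C1O[C@H](C)[C@@H](C)C2=O | intermediate
27 | 3-phenylprop-2-ynal | O=CC#Cc1ccccc1 | starting material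
28 | O7 enol lactone of the target (4-phenyl-3,4-dihydropyran-2-one fused across C6–C7 of ring A, C5 as ketone) | C=C(C)[C@H](CC=C(C)C)C[C@]1(CC=C(C)C)C3=C([C@@H](CC(=O)O3)c4ccccc4)C(=O)C2=C1O[C@H](C)[C@@H](C)C2=O | intermediate
29 | O5 enol lactone of the target (4-phenyl-3,4-dihydropyran-2-one fused across C5–C6 of ring A, C7 as ketone) | C=C(C)[C@H](CC=C(C)C)C[C@]1(CC=C(C)C)C(=O)C3=C(OC(=O)C[C@H]3c4ccccc4)C2=C1O[C@H](C)[C@@H](C)C2=O | intermediate
30 | (3S)-3-{(2R,3R,8S)-5-hydroxy-2,3-dimethyl-8-(3-methylbut-2-en-1-yl)-8-[(2R)-5-methyl-2-(prop-1-en-2-yl)hex-4-en-1-yl]-4,7-dioxo-3,4,7,8-tetrahydro-2H-chromen-6-yl}-3-phenylpropanoic acid (CNP0150579.1) | C=C(C)[C@H](CC=C(C)C)C[C@]1(CC=C(C)C)C(=O)C([C@@H](CC(=O)O)c2ccccc2)=C(O)C2=C1O[C@H](C)[C@@H](C)C2=O | target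

**Step count**

Total steps: 16. Longest linear sequence: 13 steps (steps 1–7, then 11–16).

**Steps most likely to fail**

1. Step 13 (bromination at pyranone C5). The three side‑chain C=C bonds may compete for electrophilic bromine (bromonium formation, allylic bromination) and consume the reagent before substitution at C5 is complete. The fallback sets out from 19 and comes back at 22. The β‑diketone 19, whose enol is far more nucleophilic than an isolated alkene, would be brominated with NBS (1 equiv, CH2Cl2, −20 °C) to the 2‑bromo‑1,3‑diketone F1. HF·pyridine and then catalytic TsOH would remove the silyl group (hydroxy bromo diketone F2, not isolated) and close ring B with loss of water, giving 22 directly.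

2. Step 16 (carbene‑catalysed annulation). Addition of the hindered, strongly acidic enol to the acyl azolium may be slow, and facial discrimination may be insufficient, leading to low conversion or poor selectivity at the benzylic carbon. The fallback sets out from 25 and comes back at 30, forming the C–CH(Ph) bond before ring A is closed. Compound 25 would be converted at −78 °C (LiN(SiMe3)2 with Me3SiCl present) into the trimethylsilyl enol ether of its acetyl group F3. An iminium‑catalysed Mukaiyama–Michael addition of F3 to (E)‑cinnamaldehyde ((2S,5S)-5-benzyl-2-tert-butyl-3-methylimidazolidin-4-one trifluoroacetate, −20 °C, or its enantiomer as a model study requires) would give the δ‑keto aldehyde F4. Oxidation with NaClO2/NaH2PO4/2‑methylbut‑2‑ene would give the keto acid F5. LiN(SiMe3)2 (3.5 equiv, THF, −78 → 0 °C) would then close ring A by the same Dieckmann‑type step, the carboxylate being inert, to give 30.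

3. Step 7 (quaternary centre). Facial discrimination in the alkylation of the lithiated enamine may be incomplete because of the large α‑substituent, eroding the configuration at the quaternary carbon. The fallback sets out from 9 and comes back at 13. Compound 9 would be prenylated without chiral control (NaH, 4, THF/DMF), giving 13 together with its C2 epimer F6. Because the C4 centre is fixed, the two are diastereomers and would be separated by preparative HPLC, only 13 being carried on.

Further compounds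

F1 | step 13 | methyl (2S,4R)-2-{(4R,5R)-2-bromo-5-[(tert-butyldimethylsilyl)oxy]-4-methyl-3-oxohexanoyl}-7-methyl-2-(3-methylbut-2-en-1-yl)-4-(prop-1-en-2-yl)oct-6-enoate (C–Br epimers) | C=C(C)[C@H](CC=C(C)C)C[C@](CC=C(C)C)(C(=O)OC)C(=O)C(Br)C(=O)[C@H](C)[C@@H](C)O[Si](C)(C)C(C)(C)C
F2 | step 13 | methyl (2S,4R)-2-[(4R,5R)-2-bromo-5-hydroxy-4-methyl-3-oxohexanoyl]-7-methyl-2-(3-methylbut-2-en-1-yl)-4-(prop-1-en-2-yl)oct-6-enoate | C=C(C)[C@H](CC=C(C)C)C[C@](CC=C(C)C)(C(=O)OC)C(=O)C(Br)C(=O)[C@H](C)[C@@H](C)O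
F3 | step 16 | trimethylsilyl enol ether of the acetyl group of 25 | C=C(C)[C@H](CC=C(C)C)C[C@](CC=C(C)C)(C(=O)OC)C1=C(C(=C)O[Si](C)(C)C)C(=O)[C@H](C)[C@@H](C)O1
F4 | step 16 | δ-keto aldehyde (pyranone C5 acyl chain C(=O)CH2CH(Ph)CH2CHO, benzylic centre as in the target) | C=C(C)[C@H](CC=C(C)C)C[C@](CC=C(C)C)(C(=O)OC)C1=C(C(=O)C[C@@H](CC=O)c2ccccc2)C(=O)[C@H](C)[C@@H](C)O1
F5 | step 16 | δ-keto acid (pyranone C5 acyl chain C(=O)CH2CH(Ph)CH2CO2H, benzylic centre as in the target) | C=C(C)[C@H](CC=C(C)C)C[C@](CC=C(C)C)(C(=O)OC)C1=C(C(=O)C[C@@H](CC(=O)O)c2ccccc2)C(=O)[C@H](C)[C@@H](C)O1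
F6 | step 7 | methyl (2R,4R)-2-acetyl-7-methyl-2-(3-methylbut-2-en-1-yl)-4-(prop-1-en-2-yl)oct-6-enoate (C2 epimer of 13) | C=C(C)[C@H](CC=C(C)C)C[C@@](CC=C(C)C)(C(=O)OC)C(C)=O
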